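The γ-butyrolactone ring is disconnected at O1–C5 and C3–C4. C3 (α to the lactone carbonyl C2) and C4 (α to the exocyclic aroyl carbonyl) are two α-carbonyl carbons of like polarity; the route reverses the polarity of C3 with an (R)-α-bromide. In one operation an amine-catalysed oxa-Michael/enamine alkylation joins an (R)-2-bromo-3-arylpropanoic acid and acrolein: the carboxylate oxygen adds to the enal β-carbon (O1–C5) and the enamine carbon displaces bromide with inversion (C3–C4), closing the trans lactone with a formyl group at C4. That formyl group stands in for the aroyl group (aryl Grignard addition, oxidation); Evans bromination supplies the bromide and hydrogenolysis frees both phenols.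

Key step: step 5

Remark (assumption): lactone atoms are numbered O1, C2 (carbonyl), C3 (benzyl-bearing), C4 (acyl-bearing), C5 (OCH2) for all intermediates, and the trans C3/C4 arrangement is taken as the thermodynamically preferred one at the enolisable C4, as is general for 3,4-disubstituted γ-butyrolactones.

Step 1
Reactants: 1 3-(4-hydroxy-3-methoxyphenyl)propanoic acid (dihydroferulic acid)
Product: 2 3-[4-(benzyloxy)-3-methoxyphenyl]propanoic acid
Conditions: BnBr (1.1 equiv), NaOH (2.5 equiv), EtOH/H2O, reflux; then aq HCl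
Reagents that add atoms: benzyl bromide, BrCc1ccccc1
Why: Williamson etherification of the dianion, in which the phenoxide is far more nucleophilic than the carboxylate in protic solvent and any benzyl ester formed is saponified in the same pot.

Step 2
Reactants: 2 3-[4-(benzyloxy)-3-methoxyphenyl]propanoic acid; 3 (4R)-4-benzyl-1,3-oxazolidin-2-one
Product: 5 (4R)-4-benzyl-3-{3-[4-(benzyloxy)-3-methoxyphenyl]propanoyl}-1,3-oxazolidin-2-one, via mixed pivalic anhydride 4 (not isolated)
Conditions: PivCl, Et3N, THF, −20 °C; then 3, LiCl, −20 °C → rt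
Reagents that add atoms: none
Why: N-acylation of the oxazolidinone through the mixed anhydride, which is attacked at its less hindered carbonyl under LiCl activation.

Step 3
Reactants: 5 (4R)-4-benzyl-3-{3-[4-(benzyloxy)-3-methoxyphenyl]propanoyl}-1,3-oxazolidin-2-one
Product: 7 (4R)-4-benzyl-3-{(2R)-2-bromo-3-[4-(benzyloxy)-3-methoxyphenyl]propanoyl}-1,3-oxazolidin-2-one, via Z-dibutylboron enolate 6 (not isolated)
Conditions: Bu2BOTf, iPr2NEt, CH2Cl2, −78 → 0 °C; then NBS, −78 °C
Reagents that add atoms: N-bromosuccinimide, O=C1CCC(=O)N1Br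
Why: Evans asymmetric α-bromination, in which the Z-enolate is brominated on the face opposite the auxiliary benzyl group, so the (4R)-auxiliary should deliver the (2R)-bromide (future C3).

Step 4
Reactants: 7 (4R)-4-benzyl-3-{(2R)-2-bromo-3-[4-(benzyloxy)-3-methoxyphenyl]propanoyl}-1,3-oxazolidin-2-one
Product: 9 (2R)-2-bromo-3-[4-(benzyloxy)-3-methoxyphenyl]propanoic acid, via peroxy acid 8 (not isolated)
Conditions: LiOH, H2O2, THF/H2O, 0 °C; then aq Na2SO3; aq HCl
Reagents that add atoms: hydrogen peroxide (acting as LiOOH), OO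
Why: Hydroperoxide cleavage of the imide at the exocyclic carbonyl at 0 °C, followed by sulfite reduction of the peracid, is non-enolising and should leave the bromide stereocentre intact while returning the auxiliary.

Step 5
Reactants: 9 (2R)-2-bromo-3-[4-(benzyloxy)-3-methoxyphenyl]propanoic acid; 10 acrolein
Product: 12 (3R,4R)-4-{[4-(benzyloxy)-3-methoxyphenyl]methyl}-5-oxooxolane-3-carbaldehyde, via β-acyloxy enamine 11 (not isolated)
Conditions: (R)-α,α-diphenylprolinol trimethylsilyl ether (20 mol%), 2,6-lutidine (1.2 equiv), acrolein (3 equiv, slow addition), CHCl3, 0 °C → rt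
Reagents that add atoms: none
Why: Proposed new method: the amine and acrolein form an iminium ion, the carboxylate of 9 adds to its β-carbon (oxa-Michael, O1–C5), and the resulting β-acyloxy enamine 11 displaces bromide at the α-carbon of its own ester (C3–C4) before hydrolysis returns the catalyst; a base-mediated version through a β-acyloxy enolate would expel the carboxylate, whereas the neutral enamine only reverts to iminium ion and carboxylate, so the irreversible ring closure should drain the equilibrium. The closest known reaction types are the aminocatalytic iminium–enamine Michael/α-alkylation dominoes of enals with bromomalonates (cyclopropanation), the related epoxidations and aziridinations, and the amine-catalysed intramolecular α-alkylation of halo aldehydes. The lactone ring closes in a 5-exo-tet mode with the enamine double bond exocyclic to the forming ring. C3 is substrate-controlled: backside displacement inverts the (R)-bromide, which, because the substituent priorities change, is again (R) in the lactone. C4 is catalyst-controlled, the diphenyl(silyloxy)methyl group of the (R)-amine shielding one enamine face so that closure passes through the trans transition state, and as an aldehyde α-centre it also rests at the thermodynamically preferred trans arrangement. The step needs enamine C-alkylation to beat catalyst N-alkylation, phenol addition and bromide exchange at the stereocentre; the substrate should secure this because its C–Br is activated for displacement only once the carboxylate has become the ester in 11, where it sits five atoms from the enamine carbon, and because the phenol is masked as the benzyl ether.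

Step 6
Reactants: 12 (3R,4R)-4-{[4-(benzyloxy)-3-methoxyphenyl]methyl}-5-oxooxolane-3-carbaldehyde; 13 1-(benzyloxy)-4-bromo-2-methoxybenzene
Product: 15 (3R,4R)-3-{[4-(benzyloxy)-3-methoxyphenyl]methyl}-4-{[4-(benzyloxy)-3-methoxyphenyl](hydroxy)methyl}oxolan-2-one (both carbinol epimers), via arylmagnesium bromide 14 (not isolated)
Conditions: 13, Mg turnings, THF, 40 °C; then 12, THF, −78 °C; AcOH quench at −78 °C
Reagents that add atoms: none
Why: Grignard 1,2-addition to the aldehyde, which is far more electrophilic than the lactone at −78 °C; the new carbinol centre needs no control because it is oxidised in the next step, and the cold acidic quench should prevent acyl migration.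

Step 7
Reactants: 15 (3R,4R)-3-{[4-(benzyloxy)-3-methoxyphenyl]methyl}-4-{[4-(benzyloxy)-3-methoxyphenyl](hydroxy)methyl}oxolan-2-one
Product: 16 (3R,4R)-4-[4-(benzyloxy)-3-methoxybenzoyl]-3-{[4-(benzyloxy)-3-methoxyphenyl]methyl}oxolan-2-one
Conditions: Dess–Martin periodinane, CH2Cl2, 0 °C → rt
Reagents that add atoms: none
Why: Dess–Martin oxidation of the benzylic alcohol under non-basic conditions; C4, now α to the aryl ketone, rests in the thermodynamically preferred trans arrangement, so enolisation cannot erode the configuration anchored at C3.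

Step 8
Reactants: 16 (3R,4R)-4-[4-(benzyloxy)-3-methoxybenzoyl]-3-{[4-(benzyloxy)-3-methoxyphenyl]methyl}oxolan-2-one
Product: 17 (3R,4R)-4-(4-hydroxy-3-methoxybenzoyl)-3-[(4-hydroxy-3-methoxyphenyl)methyl]oxolan-2-one (target)
Conditions: H2 (1 atm), 10% Pd/C (palladium on carbon), EtOAc, rt
Reagents that add atoms: none
Why: Catalytic hydrogenolysis of both aryl benzyl ethers under neutral conditions, which should spare the electron-rich aryl ketone and the lactone and does not touch either stereocentre.

Compound list
1 | 3-(4-hydroxy-3-methoxyphenyl)propanoic acid (dihydroferulic acid) | COc1cc(CCC(=O)O)ccc1O | starting material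
2 | 3-[4-(benzyloxy)-3-methoxyphenyl]propanoic acid | COc1cc(CCC(=O)O)ccc1OCc1ccccc1 | intermediate
3 | (4R)-4-benzyl-1,3-oxazolidin-2-one | O=C1N[C@H](Cc2ccccc2)CO1 | starting material
4 | 3-[4-(benzyloxy)-3-methoxyphenyl]propanoic 2,2-dimethylpropanoic anhydride (not isolated) | COc1cc(CCC(=O)OC(=O)C(C)(C)C)ccc1OCc1ccccc1 | intermediate
5 | (4R)-4-benzyl-3-{3-[4-(benzyloxy)-3-methoxyphenyl]propanoyl}-1,3-oxazolidin-2-one | COc1cc(CCC(=O)N2C(=O)OC[C@H]2Cc2ccccc2)ccc1OCc1ccccc1 | intermediate
6 | Z-dibutylboron enolate of 5 (not isolated) | CCCCB(CCCC)O/C(=C\Cc1ccc(OCc2ccccc2)c(OC)c1)N1C(=O)OC[C@H]1Cc1ccccc1 | intermediate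
7 | (4R)-4-benzyl-3-{(2R)-2-bromo-3-[4-(benzyloxy)-3-methoxyphenyl]propanoyl}-1,3-oxazolidin-2-one | COc1cc(C[C@@H](Br)C(=O)N2C(=O)OC[C@H]2Cc2ccccc2)ccc1OCc1ccccc1 | intermediate
8 | (2R)-2-bromo-3-[4-(benzyloxy)-3-methoxyphenyl]propaneperoxoic acid (not isolated) | OOC(=O)[C@H](Br)Cc1ccc(OCc2ccccc2)c(OC)c1 | intermediate
9 | (2R)-2-bromo-3-[4-(benzyloxy)-3-methoxyphenyl]propanoic acid | OC(=O)[C@H](Br)Cc1ccc(OCc2ccccc2)c(OC)c1 | intermediate
10 | acrolein (prop-2-enal) | C=CC=O | starting material
11 | (E)-3-{(2R)-2-[diphenyl(trimethylsilyloxy)methyl]pyrrolidin-1-yl}prop-2-en-1-yl (2R)-2-bromo-3-[4-(benzyloxy)-3-methoxyphenyl]propanoate (β-acyloxy enamine, not isolated) | C[Si](C)(C)OC(c1ccccc1)(c1ccccc1)[C@H]1CCCN1/C=C/COC(=O)[C@H](Br)Cc1ccc(OCc2ccccc2)c(OC)c1 | intermediate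
12 | (3R,4R)-4-{[4-(benzyloxy)-3-methoxyphenyl]methyl}-5-oxooxolane-3-carbaldehyde | COc1cc(C[C@H]2C(=O)OC[C@@H]2C=O)ccc1OCc1ccccc1 | intermediate
13 | 1-(benzyloxy)-4-bromo-2-methoxybenzene | COc1cc(Br)ccc1OCc1ccccc1 | starting material
14 | [4-(benzyloxy)-3-methoxyphenyl]magnesium bromide (not isolated) | COc1cc([Mg]Br)ccc1OCc1ccccc1 | intermediate
15 | (3R,4R)-3-{[4-(benzyloxy)-3-methoxyphenyl]methyl}-4-{[4-(benzyloxy)-3-methoxyphenyl](hydroxy)methyl}oxolan-2-one (carbinol epimers) | COc1cc(C[C@H]2C(=O)OC[C@@H]2C(O)c2ccc(OCc3ccccc3)c(OC)c2)ccc1OCc1ccccc1 | intermediate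
16 | (3R,4R)-4-[4-(benzyloxy)-3-methoxybenzoyl]-3-{[4-(benzyloxy)-3-methoxyphenyl]methyl}oxolan-2-one | COc1cc(C[C@H]2C(=O)OC[C@@H]2C(=O)c2ccc(OCc3ccccc3)c(OC)c2)ccc1OCc1ccccc1 | intermediate
17 | (3R,4R)-4-(4-hydroxy-3-methoxybenzoyl)-3-[(4-hydroxy-3-methoxyphenyl)methyl]oxolan-2-one | COc1cc(C[C@H]2C(=O)OC[C@@H]2C(=O)c2ccc(O)c(OC)c2)ccc1O | target

Total step count: 8
Longest linear sequence: 8 steps (1 → 2 → 5 → 7 → 9 → 12 → 15 → 16 → 17)

Steps most likely to fail

Step 5 (Proposed new method). The oxa-Michael equilibrium may not be drained by ring closure: the catalyst may be N-alkylated by the bromide, acrolein may oligomerise through its enamine, or bromide exchange may erode the C3 configuration before closure. The fallback uses known chemistry and builds the same lactone stepwise. It sets out from 2, which is acylated as in step 2 (via 4) onto (4S)-4-benzyl-1,3-oxazolidin-2-one to give the enantiomeric-auxiliary imide F1. Its sodium enolate (NaHMDS, THF, −78 °C) is alkylated with 2-bromo-1-[4-(benzyloxy)-3-methoxyphenyl]ethan-1-one F2, made from the commercial acetophenone with CuBr2 in EtOAc/CHCl3. This Evans alkylation should give the (2R)-γ-keto imide F3 and so sets C3. LiOH/H2O2 cleavage gives the γ-keto acid F4. Aqueous formaldehyde/NaOH hydroxymethylates the ketone α-CH2 to the hydroxymethyl keto acid F5 (not isolated), which lactonises on acidification to the trans lactone. The fallback comes back to the route at 16, so steps 6 and 7 are not needed.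

Step 6. The Grignard reagent may enolise the α-branched aldehyde instead of adding, and the new magnesium alkoxide may attack the lactone carbonyl (acyl migration to the isomeric lactone). The fallback sets out from 12 and avoids a free carbinol altogether. Pinnick oxidation (NaClO2, NaH2PO4, 2-methyl-2-butene, tBuOH/H2O) gives the lactone acid F6. Oxalyl chloride with catalytic DMF gives the acid chloride F7. An acyl Negishi coupling (Pd(PPh3)4, THF, 0 °C → rt) with [4-(benzyloxy)-3-methoxyphenyl]zinc chloride F8, made from 14 and ZnCl2, should give the ketone directly. The fallback comes back to the route at 16, and epimerisation at C4 on the way is harmless because it converges on trans.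

Step 8. Over-reduction of the benzylic ketone to the carbinol or methylene may compete with O-debenzylation on palladium. The fallback sets out from 16 and replaces hydrogenolysis by non-reductive Lewis-acid dealkylation: BCl3 with pentamethylbenzene as benzyl-cation scavenger, CH2Cl2, −78 °C. It comes back to the route at 17 and makes no new compound.

Further compounds
F1 | step 5 | (4S)-4-benzyl-3-{3-[4-(benzyloxy)-3-methoxyphenyl]propanoyl}-1,3-oxazolidin-2-one | COc1cc(CCC(=O)N2C(=O)OC[C@@H]2Cc2ccccc2)ccc1OCc1ccccc1
F2 | step 5 | 2-bromo-1-[4-(benzyloxy)-3-methoxyphenyl]ethan-1-one | COc1cc(C(=O)CBr)ccc1OCc1ccccc1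
F3 | step 5 | (4S)-4-benzyl-3-{(2R)-2-{[4-(benzyloxy)-3-methoxyphenyl]methyl}-4-[4-(benzyloxy)-3-methoxyphenyl]-4-oxobutanoyl}-1,3-oxazolidin-2-one | COc1cc(C[C@H](CC(=O)c2ccc(OCc3ccccc3)c(OC)c2)C(=O)N2C(=O)OC[C@@H]2Cc2ccccc2)ccc1OCc1ccccc1
F4 | step 5 | (2R)-2-{[4-(benzyloxy)-3-methoxyphenyl]methyl}-4-[4-(benzyloxy)-3-methoxyphenyl]-4-oxobutanoic acid | COc1cc(C[C@H](CC(=O)c2ccc(OCc3ccccc3)c(OC)c2)C(=O)O)ccc1OCc1ccccc1
F5 | step 5 | (2R)-2-{[4-(benzyloxy)-3-methoxyphenyl]methyl}-3-(hydroxymethyl)-4-[4-(benzyloxy)-3-methoxyphenyl]-4-oxobutanoic acid (C3 epimers) | COc1cc(C[C@H](C(CO)C(=O)c2ccc(OCc3ccccc3)c(OC)c2)C(=O)O)ccc1OCc1ccccc1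
F6 | step 6 | (3R,4R)-4-{[4-(benzyloxy)-3-methoxyphenyl]methyl}-5-oxooxolane-3-carboxylic acid | COc1cc(C[C@H]2C(=O)OC[C@@H]2C(=O)O)ccc1OCc1ccccc1
F7 | step 6 | (3R,4R)-4-{[4-(benzyloxy)-3-methoxyphenyl]methyl}-5-oxooxolane-3-carbonyl chloride | COc1cc(C[C@H]2C(=O)OC[C@@H]2C(=O)Cl)ccc1OCc1ccccc1
F8 | step 6 | [4-(benzyloxy)-3-methoxyphenyl]zinc chloride | COc1cc([Zn]Cl)ccc1OCc1ccccc1
F0 | step 8 | none | none
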